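If the 0.050 M of solid substrate in this flask has dissolved well before the reading, the question turns on how the enzyme clears a falling concentration of starting material, so I reckoned that.

    starting material + enzyme → target + enzyme, rate k1*[starting material]^2.5*[enzyme]/(1 + ([starting material]/Kh1)^2.5) (Kh1 = 0.0648 M, k1 = 2.86 × 10⁵ M⁻²·⁵ s⁻¹)
    solid substrate ⇌ starting material, rate k2*(cs2 - [starting material]) while solid is left; crystals form when [starting material] > cs2 (cs2 = 36 mM, k2 = 0.0886 s⁻¹)

solid substrate 0.050 M; enzyme 25 µM; time 2.0 min

* how much target there is at 2.0 min, in percent of the solid substrate charged
* concentration of starting material in solution at 2.0 min, in percent of saturation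

- solid substrate is a solid; its amount is given per volume of the solution
- at the start none of the solid substrate is in solution
- starting material means what is dissolved; the solid is not counted in it
- run time (flask): 2.0 min

**Filling up.** I wrote A for dissolved starting material and C for enzyme. Left to itself, dissolution approaches saturation with the time 11.3 s, the inverse of its coefficient.

**The balance.** A then levels off in a quasi-steady state. I tried B = 27.0 mM, where step 2 delivers 0.797 mM s⁻¹ and step 1 takes 0.770 mM s⁻¹, which is close enough.

**The clearing time.** At B the denominator of step 1 is 1.11, and it shrinks as A falls, so I dropped it. Then A to the power −1.50 climbs linearly in time, with a slope of 1.50 times the rate constant times C. I wrote θ = 21.0 s for the time in which this climb adds its own value at B, the clearing time, and it is longer than the filling time.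

**The solid's end.** The charge is dissolved once A holds B and target holds the rest. At 0.797 mM s⁻¹ after a lag of 11.3 s, I put that at T = 40.1 s, less than the run.

**The tail.** Starting from B at T, ln(B/A) grows as 0.667 of the logarithm of one plus (t − T)/θ, where t is the time, and this gave A = 9.49 mM at 2.0 min. That means y = 81.0% and sat = 26.4%.

**The result.** The forecast gave y = 81% (78% to 84%) and sat = 27% (23% to 31%), on the grounds that “Dissolution and enzymatic consumption balance”. The simulation gave y = 80.6% and sat = 27.0%, which is A = 9.70 mM against my 9.49 mM.

**The later reading.** I kept θ = 21.0 s, B and T for a neighbouring flask, identical but read at 5.0 min. They gave A = 4.79 mM, which is 9.58% of the charge, leaving 90.4% as target. That neighbouring flask held 9.68% as starting material and 90.3% as target.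

(The constants used here come from no measurement; what happens was integrated by code.)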